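**Assumption:** 4-allyl-2,6-dimethoxyphenol, ethyl bromoacetate, veratraldehyde and (R)-4-benzyl-2-oxazolidinone are bought as such.

## Retrosynthetic overview

1. Target 16 (erythro, 1R,2S) ⇐ chelation-controlled reduction of (S)-α-aryloxy ketone 15 ⇐ oxidation of threo alcohol 14. A syn aldol gives the threo series, so C7 is re-set from C8.
2. 14 ⇐ C9 methyl by deoxygenation (CH2OTs → CH3) of aldol-derived 1,3-diol 12.
3. Key C7–C8 bond: Evans syn aldol of aryloxyacetyl imide 7 (boron Z-enolate) with veratraldehyde 8. This fixes C8 absolutely.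
4. 7 ⇐ aryloxyacetic acid 4 ⇐ O-alkylation of phenol 1 with ethyl bromoacetate 2.
5. No ring is formed: both benzene rings are bought, and the oxazolidinone ring is a recovered auxiliary.

## Route

**Step 1**
Reactants: 1 4-allyl-2,6-dimethoxyphenol; 2 ethyl bromoacetate
Product: 3 ethyl 2-(4-allyl-2,6-dimethoxyphenoxy)acetate
Conditions: K2CO3, acetone, reflux
Reagents that add atoms: none
Why: Williamson ether synthesis (SN2 of the phenoxide on an activated α-bromo ester); carbonate is too mild to isomerise the allyl group.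

**Step 2**
Reactants: 3 ethyl 2-(4-allyl-2,6-dimethoxyphenoxy)acetate
Product: 4 2-(4-allyl-2,6-dimethoxyphenoxy)acetic acid
Conditions: LiOH, THF/H2O, rt; then 1 M HCl
Reagents that add atoms: lithium hydroxide, [Li+].[OH-]
Why: Ester saponification; nothing else in the molecule is base-labile.

**Step 3**
Reactants: 4 2-(4-allyl-2,6-dimethoxyphenoxy)acetic acid; 5 (R)-4-benzyl-2-oxazolidinone
Product: 7 (R)-4-benzyl-3-[2-(4-allyl-2,6-dimethoxyphenoxy)acetyl]oxazolidin-2-one, via mixed pivalic anhydride 6 (not isolated)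
Conditions: t-BuCOCl, Et3N, THF, −20 °C; then 5, LiCl, −20 °C → rt
Reagents that add atoms: none
Why: N-acylation of the auxiliary through a mixed anhydride (LiCl/Et3N protocol); the oxazolidinone attacks the unhindered aryloxyacetyl carbonyl, not the pivaloyl one.

**Step 4**
Reactants: 7 (R)-4-benzyl-3-[2-(4-allyl-2,6-dimethoxyphenoxy)acetyl]oxazolidin-2-one; 8 3,4-dimethoxybenzaldehyde (veratraldehyde)
Product: 11 (R)-4-benzyl-3-[(2R,3S)-2-(4-allyl-2,6-dimethoxyphenoxy)-3-(3,4-dimethoxyphenyl)-3-hydroxypropanoyl]oxazolidin-2-one, via Z-dibutylboron enolate 9 (not isolated), via dibutylboron aldolate 10 (not isolated)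
Conditions: Bu2BOTf, iPr2NEt, CH2Cl2, 0 °C; 8, −78 → 0 °C; pH 7 buffer, MeOH, 30% H2O2, 0 °C
Reagents that add atoms: none
Why: Evans syn glycolate aldol: the Z-boron enolate reacts through a Zimmerman–Traxler chair on the face away from the benzyl group, giving the (2R,3S) syn adduct, whose C2 is C8 of the target with the correct absolute configuration.

**Step 5**
Reactants: 11 the syn aldol adduct
Product: 12 (1S,2S)-2-(4-allyl-2,6-dimethoxyphenoxy)-1-(3,4-dimethoxyphenyl)propane-1,3-diol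
Conditions: LiBH4, MeOH (1 equiv), THF, 0 °C
Reagents that add atoms: none
Why: Reductive cleavage of the N-acyl oxazolidinone to the primary alcohol; both stereocentres are untouched (the C2 descriptor changes only through CIP priorities) and the auxiliary is recovered.

**Step 6**
Reactants: 12 the threo 1,3-diol
Product: 13 (2S,3S)-2-(4-allyl-2,6-dimethoxyphenoxy)-3-(3,4-dimethoxyphenyl)-3-hydroxypropyl 4-methylbenzenesulfonate
Conditions: TsCl (1.1 equiv), Et3N, DMAP (cat.), CH2Cl2, 0 °C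
Reagents that add atoms: p-toluenesulfonyl chloride, Cc1ccc(cc1)S(=O)(=O)Cl
Why: Chemoselective sulfonylation of the primary hydroxyl over the hindered secondary benzylic one.

**Step 7**
Reactants: 13 the primary tosylate
Product: 14 (1S,2S)-2-(4-allyl-2,6-dimethoxyphenoxy)-1-(3,4-dimethoxyphenyl)propan-1-ol (threo)
Conditions: LiEt3BH, THF, 0 °C → rt
Reagents that add atoms: none
Why: SN2 hydride displacement of a primary tosylate turns C9 into the methyl group; no stereocentre is involved and the allyl group and aryl ethers are inert to the reagent.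

**Step 8**
Reactants: 14 the threo alcohol
Product: 15 (S)-2-(4-allyl-2,6-dimethoxyphenoxy)-1-(3,4-dimethoxyphenyl)propan-1-one
Conditions: Dess–Martin periodinane, CH2Cl2, 0 °C → rt
Reagents that add atoms: none
Why: Dess–Martin oxidation is non-basic, so the C8 stereocentre next to the new ketone is kept while the wrongly configured C7 carbinol is erased.

**Step 9**
Reactants: 15 the (S)-α-aryloxy ketone
Product: 16 (1R,2S)-2-(4-allyl-2,6-dimethoxyphenoxy)-1-(3,4-dimethoxyphenyl)propan-1-ol (target, erythro)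
Conditions: Zn(BH4)2 (from ZnCl2 + NaBH4), Et2O, −20 → 0 °C
Reagents that add atoms: none
Why: Cram-chelate 1,2-induction: zinc bridges the ketone oxygen and the C8 aryl ether oxygen, and hydride adds from the face of the C8 hydrogen, giving the erythro (1R) alcohol; the ketone is reduced far faster than the allyl group is hydroborated at this temperature.

## Compound list

1 | 4-allyl-2,6-dimethoxyphenol | C=CCc1cc(OC)c(O)c(OC)c1 | starting material
2 | ethyl bromoacetate | CCOC(=O)CBr | starting material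
3 | ethyl 2-(4-allyl-2,6-dimethoxyphenoxy)acetate | C=CCc1cc(OC)c(OCC(=O)OCC)c(OC)c1 | intermediate
4 | 2-(4-allyl-2,6-dimethoxyphenoxy)acetic acid | C=CCc1cc(OC)c(OCC(O)=O)c(OC)c1 | intermediate
5 | (R)-4-benzyl-2-oxazolidinone | O=C1N[C@H](Cc2ccccc2)CO1 | starting material
6 | 2-(4-allyl-2,6-dimethoxyphenoxy)acetic pivalic anhydride (not isolated) | C=CCc1cc(OC)c(OCC(=O)OC(=O)C(C)(C)C)c(OC)c1 | intermediate
7 | (R)-4-benzyl-3-[2-(4-allyl-2,6-dimethoxyphenoxy)acetyl]oxazolidin-2-one | C=CCc1cc(OC)c(OCC(=O)N2[C@H](Cc3ccccc3)COC2=O)c(OC)c1 | intermediate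
8 | 3,4-dimethoxybenzaldehyde | COc1ccc(C=O)cc1OC | starting material
9 | Z-dibutylboron enolate of 7 (not isolated) | C=CCc1cc(OC)c(O/C=C(\OB(CCCC)CCCC)N2[C@H](Cc3ccccc3)COC2=O)c(OC)c1 | intermediate
10 | dibutylboron aldolate of 11 (not isolated) | C=CCc1cc(OC)c(O[C@H]([C@@H](OB(CCCC)CCCC)c2ccc(OC)c(OC)c2)C(=O)N2[C@H](Cc3ccccc3)COC2=O)c(OC)c1 | intermediate
11 | (R)-4-benzyl-3-[(2R,3S)-2-(4-allyl-2,6-dimethoxyphenoxy)-3-(3,4-dimethoxyphenyl)-3-hydroxypropanoyl]oxazolidin-2-one | C=CCc1cc(OC)c(O[C@H]([C@@H](O)c2ccc(OC)c(OC)c2)C(=O)N2[C@H](Cc3ccccc3)COC2=O)c(OC)c1 | intermediate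
12 | (1S,2S)-2-(4-allyl-2,6-dimethoxyphenoxy)-1-(3,4-dimethoxyphenyl)propane-1,3-diol | C=CCc1cc(OC)c(O[C@H]([C@@H](O)c2ccc(OC)c(OC)c2)CO)c(OC)c1 | intermediate
13 | (2S,3S)-2-(4-allyl-2,6-dimethoxyphenoxy)-3-(3,4-dimethoxyphenyl)-3-hydroxypropyl 4-methylbenzenesulfonate | C=CCc1cc(OC)c(O[C@H]([C@@H](O)c2ccc(OC)c(OC)c2)COS(=O)(=O)c2ccc(C)cc2)c(OC)c1 | intermediate
14 | (1S,2S)-2-(4-allyl-2,6-dimethoxyphenoxy)-1-(3,4-dimethoxyphenyl)propan-1-ol | C=CCc1cc(OC)c(O[C@@H](C)[C@@H](O)c2ccc(OC)c(OC)c2)c(OC)c1 | intermediate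
15 | (S)-2-(4-allyl-2,6-dimethoxyphenoxy)-1-(3,4-dimethoxyphenyl)propan-1-one | C=CCc1cc(OC)c(O[C@@H](C)C(=O)c2ccc(OC)c(OC)c2)c(OC)c1 | intermediate
16 | (1R,2S)-2-(4-allyl-2,6-dimethoxyphenoxy)-1-(3,4-dimethoxyphenyl)propan-1-ol | C=CCc1cc(OC)c(O[C@@H](C)[C@H](O)c2ccc(OC)c(OC)c2)c(OC)c1 | target

## Summary

Total step count: 9. Longest linear sequence: 9 steps (1 → 16).

**Steps most likely to fail, with fallbacks**

Step 4 (boron aldol of a hindered, chelating aryloxyacetyl imide with an electron-rich aldehyde). The fallback sets out from 7 and comes back at 15. C8 is set by auxiliary-controlled enolate methylation instead. Treating 7 with NaN(SiMe3)2 in THF at −78 °C and then MeI gives (R)-4-benzyl-3-[(S)-2-(4-allyl-2,6-dimethoxyphenoxy)propanoyl]oxazolidin-2-one F1, the electrophile entering anti to the benzyl group of the chelated Z-enolate. Transamination with Me(MeO)NH·HCl/AlMe3 in CH2Cl2 gives (S)-2-(4-allyl-2,6-dimethoxyphenoxy)-N-methoxy-N-methylpropanamide F2. Single addition of 3,4-dimethoxyphenylmagnesium bromide F3 (made from 4-bromo-1,2-dimethoxybenzene and Mg in THF) to F2 at 0 °C gives ketone 15, and the route resumes at step 9.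

Step 7 (hydride displacement next to a free C7 alkoxide; possible oxetane formation or elimination to the enol ether). The fallback sets out from 11 and comes back at 14. The hydroxyl is masked before the reductions. TBSOTf/2,6-lutidine on 11 gives (R)-4-benzyl-3-[(2R,3S)-2-(4-allyl-2,6-dimethoxyphenoxy)-3-(tert-butyldimethylsilyloxy)-3-(3,4-dimethoxyphenyl)propanoyl]oxazolidin-2-one F4. LiBH4 gives (2S,3S)-2-(4-allyl-2,6-dimethoxyphenoxy)-3-(tert-butyldimethylsilyloxy)-3-(3,4-dimethoxyphenyl)propan-1-ol F5. TsCl/Et3N/DMAP gives the corresponding primary tosylate F6. LiEt3BH gives tert-butyl{[(1S,2S)-2-(4-allyl-2,6-dimethoxyphenoxy)-1-(3,4-dimethoxyphenyl)propyl]oxy}dimethylsilane F7. Bu4NF in THF then releases 14.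

Step 9 (erythro:threo ratio of the reduction, and the configurational stability of C8 in ketone 15). The fallback sets out from 14 and comes back at 16, avoiding the ketone altogether. Mitsunobu inversion of the benzylic alcohol of 14 (4-nitrobenzoic acid, PPh3, DIAD, toluene, −20 °C) gives (1R,2S)-2-(4-allyl-2,6-dimethoxyphenoxy)-1-(3,4-dimethoxyphenyl)propyl 4-nitrobenzoate F8. Methanolysis with K2CO3 in MeOH gives 16.

## Further compounds

F1 | step 4 | (R)-4-benzyl-3-[(S)-2-(4-allyl-2,6-dimethoxyphenoxy)propanoyl]oxazolidin-2-one | C=CCc1cc(OC)c(O[C@@H](C)C(=O)N2[C@H](Cc3ccccc3)COC2=O)c(OC)c1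
F2 | step 4 | (S)-2-(4-allyl-2,6-dimethoxyphenoxy)-N-methoxy-N-methylpropanamide | C=CCc1cc(OC)c(O[C@@H](C)C(=O)N(C)OC)c(OC)c1
F3 | step 4 | 3,4-dimethoxyphenylmagnesium bromide | COc1ccc([Mg]Br)cc1OC
F4 | step 7 | (R)-4-benzyl-3-[(2R,3S)-2-(4-allyl-2,6-dimethoxyphenoxy)-3-(tert-butyldimethylsilyloxy)-3-(3,4-dimethoxyphenyl)propanoyl]oxazolidin-2-one | C=CCc1cc(OC)c(O[C@H]([C@@H](O[Si](C)(C)C(C)(C)C)c2ccc(OC)c(OC)c2)C(=O)N2[C@H](Cc3ccccc3)COC2=O)c(OC)c1
F5 | step 7 | (2S,3S)-2-(4-allyl-2,6-dimethoxyphenoxy)-3-(tert-butyldimethylsilyloxy)-3-(3,4-dimethoxyphenyl)propan-1-ol | C=CCc1cc(OC)c(O[C@H]([C@@H](O[Si](C)(C)C(C)(C)C)c2ccc(OC)c(OC)c2)CO)c(OC)c1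
F6 | step 7 | (2S,3S)-2-(4-allyl-2,6-dimethoxyphenoxy)-3-(tert-butyldimethylsilyloxy)-3-(3,4-dimethoxyphenyl)propyl 4-methylbenzenesulfonate | C=CCc1cc(OC)c(O[C@H]([C@@H](O[Si](C)(C)C(C)(C)C)c2ccc(OC)c(OC)c2)COS(=O)(=O)c2ccc(C)cc2)c(OC)c1
F7 | step 7 | tert-butyl{[(1S,2S)-2-(4-allyl-2,6-dimethoxyphenoxy)-1-(3,4-dimethoxyphenyl)propyl]oxy}dimethylsilane | C=CCc1cc(OC)c(O[C@@H](C)[C@@H](O[Si](C)(C)C(C)(C)C)c2ccc(OC)c(OC)c2)c(OC)c1
F8 | step 9 | (1R,2S)-2-(4-allyl-2,6-dimethoxyphenoxy)-1-(3,4-dimethoxyphenyl)propyl 4-nitrobenzoate | C=CCc1cc(OC)c(O[C@@H](C)[C@H](OC(=O)c2ccc(cc2)[N+](=O)[O-])c2ccc(OC)c(OC)c2)c(OC)c1
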